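The runs stem from a simulated flask for an exercise, noise included.

A small charge of free catalyst stands against a far larger charge of reagent, so the useful question is how many times each catalyst turns over in the time allowed.

| setting | winter | dawn | eta | theta | zeta | epsilon |
|---|---|---|---|---|---|---|
| starting material | 0.020 M | 0.020 M | 0.020 M | 0.020 M | 0.020 M | 0.020 M |
| reagent | 0.014 M | 0.014 M | 0.0140 M | 0.0140 M | 0.0140 M | 0.0140 M |
| free catalyst | 0.18 mM | 0.89 mM | 0.040 mM | 0.12 mM | 0.30 mM | 1.0 mM |
| remark | run made earlier | run made earlier |  |  |  |  |
| time |  |  | 8.0 h | 8.0 h | 8.0 h | 8.0 h |

| run | time / h | target / % | starting material / % |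
|---|---|---|---|
| winter | 0.667 | 0 | 99.7 |
| winter | 1.33 | 0.6 | 98.9 |
| winter | 3.00 | 0 | 98.4 |
| winter | 8.00 | 3.2 | 96.1 |
| dawn | 2.00 | 3.3 | 95.2 |
| dawn | 4.00 | 8.4 | 92.1 |
| dawn | 6.00 | 11.2 | 86.4 |
| dawn | 8.00 | 15.3 | 82.5 |

(scatter of a reading: 0.5 percentage points)

* amount of target at the end, in percent of the starting material charged for eta, theta, zeta, epsilon, in this order
* how the row runs (rises, then falls / falls all the way / falls, then rises / rises all the way / hardly changes)

- the earlier runs were read with a standard deviation of 0.5 percentage points
- "hardly changes" means that all values lie within two and a half points (for a concentration: within two and a half percent of the largest)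

That count, the turnover number, is target formed per catalyst charged. Dawn gives 3.44 in 8.0 h. Winter gives 3.56, but it rests on a reading of 3.2% with a scatter of 0.5 percentage points, so dawn carries the reckoning.

Suppose turnover ignores the running down of the charges. Then dawn's figure carries over unchanged, and eta, theta and zeta, each with less catalyst than dawn, reach 0.688%, 2.06% and 5.16%. This is the lower edge of the bracket.

For the upper edge, suppose the rate follows c(reagent) and c(starting material) together, with one reagent used per target. Dawn then averaged 89.1% of its reagent and 92.3% of its starting material. Dividing these out leaves the full-charge turnover number 4.18, the count in 8.0 h with the charges held undiminished. It gives eta 0.836%, theta 2.51% and zeta 6.27%.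

Epsilon has more catalyst than dawn, so its depletion has to be iterated. The first answer is 20.9%. Putting that back into the mean levels gives 15.9%, and going round once more gives 17.0%. That value for epsilon stands above the upper edge for zeta, so on this reckoning the row rises from eta to epsilon.

The forecast gives 0.7%, 2.1%, 5.2% and 17%, and says the row rises all the way, calling the reaction “about first order in free catalyst”. Its values for eta, theta and zeta sit on the lower edge, and its epsilon value lies close to the iterated one.

The flasks give 0.814%, 2.40%, 5.77% and 16.5%, so the row rises all the way.

    reagent + free catalyst → catalyst intermediate A (k = 0.0730 M⁻¹ s⁻¹)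
    catalyst intermediate C → free catalyst + target (k = 7.40 × 10⁻⁴ s⁻¹)
    free catalyst → spent catalyst (k = 4.80 × 10⁻⁶ s⁻¹)
    starting material + catalyst intermediate A → catalyst intermediate B (k = 0.0120 M⁻¹ s⁻¹)
    catalyst intermediate B → catalyst intermediate C (k = 0.0410 s⁻¹)
    2 catalyst intermediate C ⇌ resting dimer, settled at all times (K = 320 M⁻¹)
    free catalyst + target → free catalyst + over-reaction product (k = 0.0420 M⁻¹ s⁻¹)

In eta at 8.00 h, catalyst intermediate A, the resting state of the round, holds 62.4% of the catalyst charged, more than catalyst intermediate C with 20.1% or free catalyst with 14.7%. Zeta ended with 93.8% of its starting material and 89.8% of its reagent. Taking the mean of each level from charge to end, 4.18 falls to 3.84 turnovers, which is 5.76% of the starting material charged.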